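**Retrosynthetic overview**

- The C3–aroyl bond is made last: (R)-4-(3,4-dimethoxybenzyl)butyrolactone plus O-benzylvanillin by aldol addition and oxidation, the C3–H between two carbonyls letting C3 settle trans to C4.
- The lactone comes from a (Z)-(R)-1-alkenyl p-tolyl sulfoxide and dichloroketene: O-acylation, [3,3]-sigmatropic shift and thionium capture make C3–C4 and O1–C5 in one operation and pass the sulfur chirality to C4; the two chlorines on C3 and the arylthio group on C5 are then removed reductively.
- Enabling feature: in the γ-lactone ring O1–C2(=O)–C3–C4–C5, C5 is an unsubstituted CH2 next to the stereocentre C4, so C4=C5 can be the C=C of a vinyl sulfoxide with sulfur on C5; C3 is a CH flanked by the lactone and ketone carbonyls, so it can enter as the CCl2 end of a ketene and take the aroyl group late.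
- The vinyl sulfoxide comes from an alkynyl sulfoxide by cis-hydrogenation, that from 3-(3,4-dimethoxyphenyl)propyne and menthyl (S)-p-toluenesulfinate, and the alkyne from 3,4-dimethoxyphenyl Grignard reagent and methoxyallene.
- Ring order: both benzene rings are bought; the γ-lactone is the only ring formed, in step 4.

Key step: step 4

Assumption: the sense of sulfur-to-carbon chirality transfer in the key step is taken from the chair-like sigmatropic transition state with p-tolyl pseudo-equatorial. Under it the (R)-(Z)-sulfoxide leads to the (4R) series; if the sense proved opposite, the (E)-isomer of the same sulfoxide (hydride reduction of the same alkynyl sulfoxide) would be carried through the same steps.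

**Step 1**
Reactants: 1 4-bromo-1,2-dimethoxybenzene; 2 methoxyallene (1-methoxypropa-1,2-diene)
Product: 4 3-(3,4-dimethoxyphenyl)prop-1-yne, via 3,4-dimethoxyphenylmagnesium bromide 3 (not isolated)
Conditions: Mg, THF, 65 °C; then 2, CuBr (5 mol %), Et2O–THF, −20 → 20 °C; aq NH4Cl
Reagents that add atoms: none
Why: Magnesium insertion gives the aryl Grignard reagent, which under CuBr catalysis attacks the terminal CH2 of methoxyallene with loss of methoxide (copper-catalysed SN2' substitution of an allenyl ether), the established way to 3-aryl-1-propynes; no stereocentre is formed.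

**Step 2**
Reactants: 4 3-(3,4-dimethoxyphenyl)prop-1-yne; 5 (1R,2S,5R)-menthyl (S)-p-toluenesulfinate
Product: 7 (S)-1,2-dimethoxy-4-[3-(p-tolylsulfinyl)prop-2-yn-1-yl]benzene, via alkynylmagnesium bromide 6 (not isolated)
Conditions: EtMgBr (1.0 equiv), THF, 0 → 25 °C; then added slowly to 5 in toluene, −20 °C; aq NH4Cl at −20 °C
Reagents that add atoms: none
Why: EtMgBr metalates only the terminal C–H and the alkynylmagnesium bromide displaces mentholate with inversion at sulfur (Andersen sulfoxide synthesis), which sets the sulfur stereocentre as S; inverse addition at low temperature should keep the benzylic propargylic CH2 from isomerising to the allene.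

**Step 3**
Reactants: 7 (S)-1,2-dimethoxy-4-[3-(p-tolylsulfinyl)prop-2-yn-1-yl]benzene
Product: 8 (R)-1,2-dimethoxy-4-[(Z)-3-(p-tolylsulfinyl)prop-2-en-1-yl]benzene
Conditions: H2 (1 atm), RhCl(PPh3)3 (5 mol %), benzene–EtOH, 25 °C, stopped after one equivalent of H2
Reagents that add atoms: none
Why: Homogeneous syn-hydrogenation of a 1-alkynyl sulfoxide with RhCl(PPh3)3 should stop at the (Z)-alkene; sulfur is untouched, its descriptor changing from S to R only because the alkenyl group ranks below p-tolyl.

**Step 4**
Reactants: 8 (R)-1,2-dimethoxy-4-[(Z)-3-(p-tolylsulfinyl)prop-2-en-1-yl]benzene; 9 trichloroacetyl chloride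
Product: 11 (4S,5R)-3,3-dichloro-4-(3,4-dimethoxybenzyl)-5-(p-tolylthio)dihydrofuran-2(3H)-one, via dichloroketene 10 (not isolated)
Conditions: 9 (2.5 equiv, slow addition), Zn(Cu) couple (5 equiv), Et2O, 0 → 35 °C
Reagents that add atoms: none
Why: Dichloroketene, released by zinc dechlorination of 9, is attacked at its carbonyl carbon by the sulfinyl oxygen of 8 to give an acyloxysulfonium dichloroenolate; this undergoes a [3,3]-sigmatropic shift that joins the CCl2 carbon (future C3) to the alkene β-carbon (future C4) and cleaves S–O, and the carboxylate then collapses onto the thionium carbon (future C5) to make O1–C5. The closest known reaction type is the Marino lactonization of 1-alkenyl aryl sulfoxides with dichloroketene, a sulfonium variant of the Claisen rearrangement ended by an additive Pummerer capture. The single ring closed, the γ-lactone, forms by 5-exo-trig attack of the carboxylate oxygen on the C=S+ carbon. C4 is set by 1,3-transfer of chirality from sulfur through a chair-like six-membered transition state with p-tolyl pseudo-equatorial and the sulfur lone pair pseudo-axial beside the pseudo-axial (Z)-CH2Ar group, so that the (R)-sulfoxide should give the spatial arrangement that is 4R in the target (4S here only by CIP priority); C5 is set cis to the benzyl group by collapse of the ion pair and is erased in step 5. The step needs O-acylation and rearrangement to outrun ketene [2+2] addition and acylation of the veratryl ring, which the nucleophilic sulfinyl oxygen and the electron-poor sulfinyl alkene secure, and it needs one chair over the other, which allylic strain between the (Z)-substituent and a pseudo-axial p-tolyl group secures.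

**Step 5**
Reactants: 11 (4S,5R)-3,3-dichloro-4-(3,4-dimethoxybenzyl)-5-(p-tolylthio)dihydrofuran-2(3H)-one
Product: 12 (R)-4-(3,4-dimethoxybenzyl)dihydrofuran-2(3H)-one
Conditions: Bu3SnH (4 equiv), AIBN (0.2 equiv), toluene, 110 °C
Reagents that add atoms: none
Why: Radical-chain stannane reduction removes both α-chlorines (α-acyl radicals) and the arylthio group of the O,S-acetal carbon (α-acyloxy radical); C4 never becomes a radical or an enolisable centre under these neutral conditions, so its configuration is kept.

**Step 6**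
Reactants: 12 (R)-4-(3,4-dimethoxybenzyl)dihydrofuran-2(3H)-one; 13 4-(benzyloxy)-3-methoxybenzaldehyde
Product: 15 (3S,4R)-3-[(4-benzyloxy-3-methoxyphenyl)(hydroxy)methyl]-4-(3,4-dimethoxybenzyl)dihydrofuran-2(3H)-one (both carbinol epimers), via lithium enolate 14 (not isolated)
Conditions: LiN(SiMe3)2 (1.05 equiv), THF, −78 °C; then 13, −78 °C; aq NH4Cl
Reagents that add atoms: none
Why: Aldol addition of the lactone lithium enolate to the aldehyde on the face away from the C4 benzyl group should set C3 trans to C4 (substrate control); the carbinol centre is uncontrolled and is removed in step 7.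

**Step 7**
Reactants: 15 (3S,4R)-3-[(4-benzyloxy-3-methoxyphenyl)(hydroxy)methyl]-4-(3,4-dimethoxybenzyl)dihydrofuran-2(3H)-one
Product: 16 (3S,4R)-3-(4-benzyloxy-3-methoxybenzoyl)-4-(3,4-dimethoxybenzyl)dihydrofuran-2(3H)-one
Conditions: Dess–Martin periodinane (1.3 equiv), CH2Cl2, 0 → 25 °C
Reagents that add atoms: none
Why: Dess–Martin oxidation converts both carbinol epimers into one ketone, and the doubly activated C3–H lets C3 equilibrate to the favoured trans (3S) arrangement.

**Step 8**
Reactants: 16 (3S,4R)-3-(4-benzyloxy-3-methoxybenzoyl)-4-(3,4-dimethoxybenzyl)dihydrofuran-2(3H)-one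
Product: 17 (3S,4R)-4-(3,4-dimethoxybenzyl)-3-(4-hydroxy-3-methoxybenzoyl)dihydrofuran-2(3H)-one (target, CNP0296372.1)
Conditions: H2 (1 atm), 10% Pd/C, EtOAc, 25 °C, stopped at full conversion of 16
Reagents that add atoms: none
Why: Hydrogenolysis of the benzyl aryl ether over Pd/C should be much faster than reduction of the electron-rich aryl ketone; C4 is untouched and C3 stays trans under thermodynamic control.

**Compound list**

1 | 4-bromo-1,2-dimethoxybenzene | COc1ccc(Br)cc1OC | starting material
2 | methoxyallene (1-methoxypropa-1,2-diene) | COC=C=C | starting material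
3 | 3,4-dimethoxyphenylmagnesium bromide | COc1ccc([Mg]Br)cc1OC | intermediate
4 | 3-(3,4-dimethoxyphenyl)prop-1-yne | COc1ccc(CC#C)cc1OC | intermediate
5 | (1R,2S,5R)-menthyl (S)-p-toluenesulfinate | CC(C)[C@@H]1CC[C@@H](C)C[C@H]1O[S@](=O)c1ccc(C)cc1 | starting material
6 | [3-(3,4-dimethoxyphenyl)prop-1-yn-1-yl]magnesium bromide | COc1ccc(CC#C[Mg]Br)cc1OC | intermediate
7 | (S)-1,2-dimethoxy-4-[3-(p-tolylsulfinyl)prop-2-yn-1-yl]benzene | COc1ccc(CC#C[S@@](=O)c2ccc(C)cc2)cc1OC | intermediate
8 | (R)-1,2-dimethoxy-4-[(Z)-3-(p-tolylsulfinyl)prop-2-en-1-yl]benzene | COc1ccc(C/C=C\[S@@](=O)c2ccc(C)cc2)cc1OC | intermediate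
9 | trichloroacetyl chloride | ClC(Cl)(Cl)C(Cl)=O | starting material
10 | dichloroketene | ClC(Cl)=C=O | intermediate
11 | (4S,5R)-3,3-dichloro-4-(3,4-dimethoxybenzyl)-5-(p-tolylthio)dihydrofuran-2(3H)-one (benzyl and arylthio cis) | O=C1O[C@H](Sc2ccc(C)cc2)[C@H](Cc2ccc(OC)c(OC)c2)C1(Cl)Cl | intermediate
12 | (R)-4-(3,4-dimethoxybenzyl)dihydrofuran-2(3H)-one | O=C1OC[C@H](Cc2ccc(OC)c(OC)c2)C1 | intermediate
13 | 4-(benzyloxy)-3-methoxybenzaldehyde | COc1cc(C=O)ccc1OCc1ccccc1 | starting material
14 | lithium enolate of 12 (lithium (R)-4-(3,4-dimethoxybenzyl)-4,5-dihydrofuran-2-olate) | [Li]OC1=C[C@@H](Cc2ccc(OC)c(OC)c2)CO1 | intermediate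
15 | (3S,4R)-3-[(4-benzyloxy-3-methoxyphenyl)(hydroxy)methyl]-4-(3,4-dimethoxybenzyl)dihydrofuran-2(3H)-one, carbinol centre as both epimers | COc1cc(C(O)[C@H]2C(=O)OC[C@@H]2Cc2ccc(OC)c(OC)c2)ccc1OCc1ccccc1 | intermediate
16 | (3S,4R)-3-(4-benzyloxy-3-methoxybenzoyl)-4-(3,4-dimethoxybenzyl)dihydrofuran-2(3H)-one | COc1cc(C(=O)[C@H]2C(=O)OC[C@@H]2Cc2ccc(OC)c(OC)c2)ccc1OCc1ccccc1 | intermediate
17 | (3S,4R)-4-(3,4-dimethoxybenzyl)-3-(4-hydroxy-3-methoxybenzoyl)dihydrofuran-2(3H)-one | COc1cc(C(=O)[C@H]2C(=O)OC[C@@H]2Cc2ccc(OC)c(OC)c2)ccc1O | target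

**Totals and risks**

Total step count: 8. Longest linear sequence: 8 steps (1 to 17).

Steps most likely to fail:

1. Step 4. The transfer of chirality from sulfur to C4 may be incomplete or of the wrong sense, or the acyloxysulfonium intermediate may divert into plain Pummerer or deoxygenation pathways. Fallback, from 3 to 12, building the ring stepwise by known chemistry: the Grignard reagent 3 opens oxetane (CuI cat., THF, 65 °C) to give 3-(3,4-dimethoxyphenyl)propan-1-ol F1. Bromoacetyl bromide and NaHCO3 in MeCN give 3-(3,4-dimethoxyphenyl)propyl bromoacetate F2. N,N'-Ditosylhydrazine and DBU in THF at 0 °C give 3-(3,4-dimethoxyphenyl)propyl diazoacetate F3. Slow addition of F3 to Rh2(4R-MPPIM)4 (dirhodium tetrakis[methyl 2-oxo-1-(3-phenylpropanoyl)imidazolidine-4(R)-carboxylate]) in CH2Cl2 at 40 °C should give 12 by enantioselective carbenoid insertion into the C–H bond two carbons from the ester oxygen. The 4R catalyst is expected to give the (R)-lactone; if it favours the other enantiomer, the 4S catalyst is used.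

2. Step 2. The benzylic propargylic CH2 may isomerise to the allenyl sulfoxide under the basic magnesium species, and excess organometallic may erode the sulfur configuration. Fallback, from 4 to 8, which also bypasses step 3: N-iodosuccinimide with AgNO3 (cat.) in acetone gives 4-(3-iodoprop-2-yn-1-yl)-1,2-dimethoxybenzene F4. Diimide (2-nitrobenzenesulfonylhydrazide, Et3N) reduces it cis to (Z)-4-(3-iodoprop-2-en-1-yl)-1,2-dimethoxybenzene F5. t-BuLi (2 equiv) in Et2O at −78 °C gives, with retention of geometry, (Z)-[3-(3,4-dimethoxyphenyl)prop-1-en-1-yl]lithium F6. Inverse addition of F6 to 5 at −78 °C should give 8 with inversion at sulfur.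

3. Step 3. Hydrogen uptake may run on to the saturated sulfoxide, or the alkene may isomerise (Z to E, or into conjugation with the arene). Fallback, from 6 to 12, with no catalytic hydrogenation and the opposite geometry/sulfur pairing: 6 is added to (1S,2R,5S)-menthyl (R)-p-toluenesulfinate, the commercial enantiomer of 5, to give (R)-1,2-dimethoxy-4-[3-(p-tolylsulfinyl)prop-2-yn-1-yl]benzene F7. iBu2AlH in THF at −78 °C (trans-hydroalumination, then protonolysis) gives (S)-1,2-dimethoxy-4-[(E)-3-(p-tolylsulfinyl)prop-2-en-1-yl]benzene F8. The conditions of step 4 should convert F8, through the same chair model, into (4S,5S)-3,3-dichloro-4-(3,4-dimethoxybenzyl)-5-(p-tolylthio)dihydrofuran-2(3H)-one F9, and the conditions of step 5 return 12.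

**Further compounds**

F1 | step 4 | 3-(3,4-dimethoxyphenyl)propan-1-ol | COc1ccc(CCCO)cc1OC
F2 | step 4 | 3-(3,4-dimethoxyphenyl)propyl bromoacetate | COc1ccc(CCCOC(=O)CBr)cc1OC
F3 | step 4 | 3-(3,4-dimethoxyphenyl)propyl diazoacetate | COc1ccc(CCCOC(=O)C=[N+]=[N-])cc1OC
F4 | step 2 | 4-(3-iodoprop-2-yn-1-yl)-1,2-dimethoxybenzene | COc1ccc(CC#CI)cc1OC
F5 | step 2 | (Z)-4-(3-iodoprop-2-en-1-yl)-1,2-dimethoxybenzene | COc1ccc(C/C=C\I)cc1OC
F6 | step 2 | (Z)-[3-(3,4-dimethoxyphenyl)prop-1-en-1-yl]lithium | COc1ccc(C/C=C\[Li])cc1OC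
F7 | step 3 | (R)-1,2-dimethoxy-4-[3-(p-tolylsulfinyl)prop-2-yn-1-yl]benzene | COc1ccc(CC#C[S@](=O)c2ccc(C)cc2)cc1OC
F8 | step 3 | (S)-1,2-dimethoxy-4-[(E)-3-(p-tolylsulfinyl)prop-2-en-1-yl]benzene | COc1ccc(C/C=C/[S@](=O)c2ccc(C)cc2)cc1OC
F9 | step 3 | (4S,5S)-3,3-dichloro-4-(3,4-dimethoxybenzyl)-5-(p-tolylthio)dihydrofuran-2(3H)-one | O=C1O[C@@H](Sc2ccc(C)cc2)[C@H](Cc2ccc(OC)c(OC)c2)C1(Cl)Cl
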